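The route cuts two bonds at the tetrasubstituted exocyclic alkene of the indane: C2–C3 of the cyclopentane ring and one C–CH3 bond of the C2=C(CH3)2 unit. Both substituents on the outer alkene carbon are methyl, so this unit maps onto a prop-1-ynyl group on C1 and alkene geometry does not matter. One palladium-catalysed cascade (benzylpalladium formation at C3, 5-exo-dig alkyne insertion, methyl transfer from boron) closes the five-membered ring and completes the alkene without touching C1. Its precursor is an (S)-diaryl propargylic methine that joins the benzodioxane (ring B) to ring A. Ring A carries an ortho chloromethyl group and an acetonide-masked salicyl alcohol.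

Key step: step 16

Numbering: indane C1 = diaryl methine, C2 = ring alkene carbon, C3 = CH2, C6 = OH, C7 = CHO. Ring A is the indane benzene ring and ring B is the benzodioxane benzene ring. The target is (1S) at C1 and (S) at the dioxane carbon.
Assumption: the sense of induction of the nickel/pybox catalyst on an aryl-substituted carbonate cannot be predicted with certainty, so the ligand in step 12 is defined as whichever of the two commercial antipodes gives the (S)-methine in a trial run.

Step 1
Reactants: 1 dimethyl 4-hydroxyisophthalate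
Product: 2 dimethyl 4-(tert-butyldimethylsilyloxy)isophthalate
Conditions: TBSCl, imidazole, DMF, rt
Reagents that add atoms: tert-butyldimethylsilyl chloride CC(C)(C)[Si](C)(C)Cl
Why: Routine phenol silylation; the bulky, non-coordinating silyl ether removes the acidic proton and shields C5, which leaves C2 as the preferred site for the next metalation.

Step 2
Reactants: 2 dimethyl 4-(tert-butyldimethylsilyloxy)isophthalate
Product: 4 dimethyl 4-(tert-butyldimethylsilyloxy)-2-formylisophthalate, via arylmagnesium chloride 3 (not isolated)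
Conditions: TMPMgCl·LiCl (1.2 equiv), THF, −20 °C; DMF, −20 °C → rt; aq NH4Cl
Reagents that add atoms: TMPMgCl·LiCl CC1(C)CCCC(C)(C)N1[Mg]Cl.[Li+].[Cl-] (MgCl of 3); N,N-dimethylformamide CN(C)C=O (formyl group of 4)
Why: Directed ortho-magnesiation with a hindered amide base should remove the ring proton flanked by both esters (the most acidic one, and esters tolerate this base at low temperature), and DMF then formylates the arylmagnesium.

Step 3
Reactants: 4 dimethyl 4-(tert-butyldimethylsilyloxy)-2-formylisophthalate; 5 prop-1-ynylmagnesium bromide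
Product: 7 racemic 1-[3-(tert-butyldimethylsilyloxy)-2,6-bis(hydroxymethyl)phenyl]but-2-yn-1-ol, via bromomagnesium alkoxide 6 (not isolated)
Conditions: 5 (1.1 equiv), THF, −78 °C; then iBu2AlH (7 equiv), −78 → 0 °C; aq potassium sodium tartrate
Reagents that add atoms: prop-1-ynylmagnesium bromide 5 CC#C[Mg]Br
Why: Chemoselective Grignard 1,2-addition to the aldehyde is followed in the same flask by exhaustive hydride reduction, so alkoxide 6 and any phthalide it forms with either neighbouring ester converge on one triol; the carbinol centre is left racemic because step 12 is stereoconvergent.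

Step 4
Reactants: 7 racemic triol
Product: 8 racemic 1-[3-(tert-butyldimethylsilyloxy)-2,6-bis(tert-butyldimethylsilyloxymethyl)phenyl]but-2-yn-1-ol
Conditions: TBSCl (2.3 equiv), imidazole, CH2Cl2–DMF, 0 °C
Reagents that add atoms: tert-butyldimethylsilyl chloride CC(C)(C)[Si](C)(C)Cl
Why: Sterically selective silylation takes the two primary benzylic alcohols and spares the doubly flanked secondary one, and using the same silyl group everywhere means a phenol-to-benzyl silyl shift in step 3 would be corrected here.

Step 5
Reactants: 8 racemic tris-silyl propargylic alcohol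
Product: 9 racemic phenyl carbonate of 8
Conditions: ClCO2Ph, pyridine, DMAP (cat.), CH2Cl2, 0 °C → rt
Reagents that add atoms: phenyl chloroformate O=C(Cl)Oc1ccccc1
Why: DMAP-catalysed O-acylation installs the aryl carbonate leaving group required for the nickel coupling, and ring A oxygen is meta to the carbinol carbon, so the carbonate should not ionise on handling.

Step 6
Reactants: 10 3-methylbut-2-en-1-ol
Product: 12 [(2R)-3,3-dimethyloxiran-2-yl]methyl 3-nitrobenzenesulfonate, via epoxy alcohol 11 (not isolated)
Conditions: Ti(OiPr)4 (5 mol %), D-(−)-diisopropyl tartrate (6 mol %), tBuOOH, 4 Å MS, CH2Cl2, −20 °C; P(OMe)3; Et3N, DMAP (cat.), 3-O2NC6H4SO2Cl, −10 °C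
Reagents that add atoms: tert-butyl hydroperoxide CC(C)(C)OO; 3-nitrobenzenesulfonyl chloride O=S(=O)(Cl)c1cccc([N+](=O)[O-])c1
Why: Sharpless asymmetric epoxidation with in-flask sulfonylation: the titanium/D-(−)-tartrate catalyst sets the (R)-oxirane carbon (the L-(+)-ester gives the 2S series with this alkene class), and the water-soluble alcohol 11 is trapped as a sulfonate that should be recrystallisable.

Step 7
Reactants: 13 3-bromo-2-hydroxy-5-methylbenzaldehyde
Product: 14 2-(allyloxy)-3-bromo-5-methylbenzaldehyde
Conditions: allyl bromide, K2CO3, DMF, rt → 50 °C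
Reagents that add atoms: allyl bromide C=CCBr
Why: Williamson etherification masks the oxygen next to bromine (future O1), so only the oxygen created in step 8 (future O4) can take up the CH2 terminus.

Step 8
Reactants: 14 2-(allyloxy)-3-bromo-5-methylbenzaldehyde
Product: 16 2-(allyloxy)-3-bromo-5-methylphenol, via aryl formate 15 (not isolated)
Conditions: mCPBA (1.3 equiv), CH2Cl2, rt; then K2CO3 (cat.), MeOH, 0 °C
Reagents that add atoms: 3-chloroperbenzoic acid O=C(OO)c1cccc(Cl)c1
Why: Baeyer–Villiger (Dakin-type) oxidation of an ortho-alkoxybenzaldehyde proceeds by aryl migration much faster than the electron-poor terminal allyl alkene is epoxidised, and the formate is removed by mild methanolysis.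

Step 9
Reactants: 16 2-(allyloxy)-3-bromo-5-methylphenol; 12 (R)-epoxy sulfonate
Product: 17 2-(allyloxy)-1-bromo-3-{[(2R)-3,3-dimethyloxiran-2-yl]methoxy}-5-methylbenzene
Conditions: Cs2CO3, DMF, rt
Reagents that add atoms: none
Why: SN2 O-alkylation at the primary sulfonate carbon; the oxirane carbons are secondary-shielded and fully substituted, so displacement is direct and the (R)-centre is untouched.

Step 10
Reactants: 17 (R)-epoxy allyl ether
Product: 19 2-[(2S)-8-bromo-6-methyl-2,3-dihydro-1,4-benzodioxin-2-yl]propan-2-ol, via free phenol 18 (not isolated)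
Conditions: Pd(PPh3)4 (3 mol %), K2CO3, MeOH, rt → 40 °C
Reagents that add atoms: none
Why: Tsuji–Trost-type deallylation (allyl passed to methanol, and the electron-rich aryl bromide is inert at this temperature) frees the phenoxide, which opens the oxirane 6-exo-tet at the less substituted carbon with inversion, converting (R) into the (S)-dioxane centre.

Step 11
Reactants: 19 (S)-benzodioxane alcohol
Product: 20 triethylsilyl ether of 19
Conditions: Et3SiOTf, 2,6-lutidine, CH2Cl2, 0 °C
Reagents that add atoms: triethylsilyl triflate CC[Si](CC)(CC)OS(=O)(=O)C(F)(F)F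
Why: Silyl triflate silylation of a tertiary alcohol removes the only acidic proton before metalation, and the group leaves with the TBS ethers in step 13 at no extra step.

Step 12
Reactants: 20 (S)-aryl bromide; 9 racemic phenyl carbonate
Product: 23 (2S)-8-{(1S)-1-[3-(tert-butyldimethylsilyloxy)-2,6-bis(tert-butyldimethylsilyloxymethyl)phenyl]but-2-yn-1-yl}-6-methyl-2-[2-(triethylsilyloxy)propan-2-yl]-2,3-dihydro-1,4-benzodioxine, via aryllithium 21 (not isolated), via arylzinc iodide 22 (not isolated)
Conditions: 20 (1.5 equiv), n-BuLi, THF, −78 °C; ZnI2, −78 °C → rt; then 9, NiCl2(dme) (10 mol %), 2,6-bis(cis-3a,8a-dihydro-8H-indeno[1,2-d]oxazol-2-yl)pyridine (13 mol %, whichever enantiomer leads to 23), DME, −20 → 10 °C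
Reagents that add atoms: n-butyllithium [Li]CCCC (lithium of 21); zinc iodide [Zn+2].[I-].[I-] (zinc and iodine of 22)
Why: Stereoconvergent nickel/pybox Negishi arylation of a racemic secondary propargylic carbonate: both enantiomers of 9 pass through one planar propargylic radical, and the chiral arylnickel complex bonds to one face, so the catalyst rather than the remote dioxane centre sets (S) at the methine.

Step 13
Reactants: 23 tetrasilyl ether
Product: 24 2-[(2S)-8-{(1S)-1-[3-hydroxy-2,6-bis(hydroxymethyl)phenyl]but-2-yn-1-yl}-6-methyl-2,3-dihydro-1,4-benzodioxin-2-yl]propan-2-ol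
Conditions: Bu4NF (5 equiv), AcOH (5 equiv), THF, 0 °C → rt
Reagents that add atoms: none
Why: Fluoride desilylation removes all four silyl groups in one operation, and the acetic acid buffer keeps the medium too weakly basic to deprotonate the diaryl propargylic C–H.

Step 14
Reactants: 24 tetraol
Product: 25 2-[(2S)-8-{(1S)-1-[6-(hydroxymethyl)-2,2-dimethyl-4H-1,3-benzodioxin-5-yl]but-2-yn-1-yl}-6-methyl-2,3-dihydro-1,4-benzodioxin-2-yl]propan-2-ol
Conditions: Me2C(OMe)2, PPTS (cat.), CH2Cl2, rt
Reagents that add atoms: 2,2-dimethoxypropane COC(C)(C)OC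
Why: Acid-catalysed transketalisation can form a six-membered ring only from the phenol and its ortho CH2OH, which distinguishes the two benzylic alcohols and leaves the future C3 carbinol free.

Step 15
Reactants: 25 acetonide alcohol
Product: 27 2-[(2S)-8-{(1S)-1-[6-(chloromethyl)-2,2-dimethyl-4H-1,3-benzodioxin-5-yl]but-2-yn-1-yl}-6-methyl-2,3-dihydro-1,4-benzodioxin-2-yl]propan-2-ol, via benzylic mesylate 26 (not isolated)
Conditions: MsCl (1.1 equiv), Et3N, LiCl, THF, 0 °C → rt
Reagents that add atoms: methanesulfonyl chloride CS(=O)(=O)Cl (mesyl group of 26); lithium chloride [Li+].[Cl-] (chlorine of 27)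
Why: Mesylation followed by SN2 chloride displacement under basic, acetonide-safe conditions is selective for the primary benzylic alcohol over the hindered tertiary one when the sulfonyl chloride is limited.

Step 16
Reactants: 27 benzylic chloride; 28 methylboronic acid
Product: 29 acetonide-protected (1S)-1-aryl-2-isopropylideneindane (C6–O and C7–CH2O tied in the 2,2-dimethyl-1,3-dioxine ring; aryl = (2S)-2-(2-hydroxypropan-2-yl)-6-methyl-2,3-dihydro-1,4-benzodioxin-8-yl)
Conditions: Pd(PPh3)4 (5 mol %), 28 (3 equiv, in portions), K3PO4 (3 equiv), THF–H2O (20:1), 60 °C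
Reagents that add atoms: methylboronic acid 28 CB(O)O
Why: Zerovalent palladium inserts into the benzylic C3–Cl bond to give a benzylpalladium chloride with no β-hydrogen, the tethered alkyne inserts syn to form C2–C3 and place palladium on the exocyclic carbon cis to C3, and base-assisted methyl transfer from boron followed by reductive elimination makes the second C–CH3 bond. The closest known reaction type is cyclic carbopalladation of an alkyne started by an aryl, vinyl or benzyl halide and ended by Suzuki–Miyaura (or Stille) capture of the vinylpalladium. The cyclopentane ring (C1, C2, C3, C3a, C7a) closes in the 5-exo-dig mode, because the three-atom tether cannot reach the distal alkyne carbon without a strained 6-endo geometry. No stereocentre is formed, C1 and the dioxane carbon are spectators, and with two methyl groups on the new alkene carbon any E/Z scrambling of the vinylpalladium has no consequence. Insertion must outrun direct benzyl–methyl coupling, which is favoured by the unimolecular ring closure, the slow transmetalation of methylboronic acid and its portionwise addition, and C1–H must stay in place, which the mild phosphate base and moderate temperature should ensure. The free tertiary alcohol and the acetonide are inert under these conditions.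

Step 17
Reactants: 29 acetonide-protected indane
Product: 30 (1S)-1-aryl-6-hydroxy-7-(hydroxymethyl)-2-isopropylideneindane (aryl as in 29)
Conditions: aq HCl (1 M), THF, rt
Reagents that add atoms: none
Why: Acid-catalysed ketal hydrolysis; the mixed phenol/benzyl alcohol acetonide is very labile, so dilute acid at room temperature should free the salicyl alcohol before the tetrasubstituted alkene or the tertiary alcohol is protonated.

Step 18
Reactants: 30 salicyl alcohol
Product: 31 diaporindene H
Conditions: MnO2 (activated, 15 equiv), CH2Cl2, rt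
Reagents that add atoms: none
Why: Heterogeneous MnO2 oxidation is selective for the benzylic alcohol and stops at the hydrogen-bonded salicylaldehyde, leaving the phenol, tertiary alcohol, alkene and both stereocentres unchanged.

Compound list
1 | dimethyl 4-hydroxyisophthalate | COC(=O)c1ccc(O)c(C(=O)OC)c1 | starting material
2 | dimethyl 4-(tert-butyldimethylsilyloxy)isophthalate | COC(=O)c1ccc(O[Si](C)(C)C(C)(C)C)c(C(=O)OC)c1 | intermediate
3 | C2-magnesiated 2 (arylmagnesium chloride) | COC(=O)c1ccc(O[Si](C)(C)C(C)(C)C)c(C(=O)OC)c1[Mg]Cl | intermediate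
4 | dimethyl 4-(tert-butyldimethylsilyloxy)-2-formylisophthalate | COC(=O)c1ccc(O[Si](C)(C)C(C)(C)C)c(C(=O)OC)c1C=O | intermediate
5 | prop-1-ynylmagnesium bromide (commercial THF solution) | CC#C[Mg]Br | starting material
6 | bromomagnesium alkoxide of dimethyl 4-(tert-butyldimethylsilyloxy)-2-(1-hydroxybut-2-ynyl)isophthalate, racemic | CC#CC(O[Mg]Br)c1c(C(=O)OC)ccc(O[Si](C)(C)C(C)(C)C)c1C(=O)OC | intermediate
7 | racemic 1-[3-(tert-butyldimethylsilyloxy)-2,6-bis(hydroxymethyl)phenyl]but-2-yn-1-ol | CC#CC(O)c1c(CO)ccc(O[Si](C)(C)C(C)(C)C)c1CO | intermediate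
8 | racemic 1-[3-(tert-butyldimethylsilyloxy)-2,6-bis(tert-butyldimethylsilyloxymethyl)phenyl]but-2-yn-1-ol | CC#CC(O)c1c(CO[Si](C)(C)C(C)(C)C)ccc(O[Si](C)(C)C(C)(C)C)c1CO[Si](C)(C)C(C)(C)C | intermediate
9 | racemic phenyl carbonate of 8 | CC#CC(OC(=O)Oc1ccccc1)c1c(CO[Si](C)(C)C(C)(C)C)ccc(O[Si](C)(C)C(C)(C)C)c1CO[Si](C)(C)C(C)(C)C | intermediate
10 | 3-methylbut-2-en-1-ol | CC(C)=CCO | starting material
11 | [(2R)-3,3-dimethyloxiran-2-yl]methanol | OC[C@H]1OC1(C)C | intermediate
12 | [(2R)-3,3-dimethyloxiran-2-yl]methyl 3-nitrobenzenesulfonate | O=S(=O)(OC[C@H]1OC1(C)C)c1cccc([N+](=O)[O-])c1 | intermediate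
13 | 3-bromo-2-hydroxy-5-methylbenzaldehyde | Cc1cc(Br)c(O)c(C=O)c1 | starting material
14 | 2-(allyloxy)-3-bromo-5-methylbenzaldehyde | C=CCOc1c(Br)cc(C)cc1C=O | intermediate
15 | 2-(allyloxy)-3-bromo-5-methylphenyl formate | C=CCOc1c(Br)cc(C)cc1OC=O | intermediate
16 | 2-(allyloxy)-3-bromo-5-methylphenol | C=CCOc1c(Br)cc(C)cc1O | intermediate
17 | 2-(allyloxy)-1-bromo-3-{[(2R)-3,3-dimethyloxiran-2-yl]methoxy}-5-methylbenzene | C=CCOc1c(Br)cc(C)cc1OC[C@H]1OC1(C)C | intermediate
18 | 2-bromo-6-{[(2R)-3,3-dimethyloxiran-2-yl]methoxy}-4-methylphenol | Cc1cc(Br)c(O)c(OC[C@H]2OC2(C)C)c1 | intermediate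
19 | 2-[(2S)-8-bromo-6-methyl-2,3-dihydro-1,4-benzodioxin-2-yl]propan-2-ol | Cc1cc(Br)c2O[C@H](C(C)(C)O)COc2c1 | intermediate
20 | triethylsilyl ether of 19 | Cc1cc(Br)c2O[C@H](C(C)(C)O[Si](CC)(CC)CC)COc2c1 | intermediate
21 | aryllithium from 20 | Cc1cc([Li])c2O[C@H](C(C)(C)O[Si](CC)(CC)CC)COc2c1 | intermediate
22 | arylzinc iodide from 21 | Cc1cc([Zn]I)c2O[C@H](C(C)(C)O[Si](CC)(CC)CC)COc2c1 | intermediate
23 | (1S,2S)-coupled tetrasilyl ether (name in step 12) | CC#C[C@@H](c1c(CO[Si](C)(C)C(C)(C)C)ccc(O[Si](C)(C)C(C)(C)C)c1CO[Si](C)(C)C(C)(C)C)c1cc(C)cc2c1O[C@H](C(C)(C)O[Si](CC)(CC)CC)CO2 | intermediate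
24 | tetraol (name in step 13) | CC#C[C@@H](c1c(CO)ccc(O)c1CO)c1cc(C)cc2c1O[C@H](C(C)(C)O)CO2 | intermediate
25 | acetonide alcohol (name in step 14) | CC#C[C@@H](c1c(CO)ccc2OC(C)(C)OCc12)c1cc(C)cc2c1O[C@H](C(C)(C)O)CO2 | intermediate
26 | benzylic mesylate of 25 | CC#C[C@@H](c1c(COS(C)(=O)=O)ccc2OC(C)(C)OCc12)c1cc(C)cc2c1O[C@H](C(C)(C)O)CO2 | intermediate
27 | benzylic chloride, precursor of the key step (name in step 15) | CC#C[C@@H](c1c(CCl)ccc2OC(C)(C)OCc12)c1cc(C)cc2c1O[C@H](C(C)(C)O)CO2 | intermediate
28 | methylboronic acid | CB(O)O | starting material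
29 | acetonide-protected (1S)-1-aryl-2-isopropylideneindane | CC(C)=C1Cc2ccc3OC(C)(C)OCc3c2[C@H]1c1cc(C)cc2c1O[C@H](C(C)(C)O)CO2 | intermediate
30 | (1S)-1-aryl-6-hydroxy-7-(hydroxymethyl)-2-isopropylideneindane | CC(C)=C1Cc2ccc(O)c(CO)c2[C@H]1c1cc(C)cc2c1O[C@H](C(C)(C)O)CO2 | intermediate
31 | diaporindene H, (1S) at the indane methine and (S) at the dioxane carbon | CC(C)=C1Cc2ccc(O)c(C=O)c2[C@H]1c1cc(C)cc2c1O[C@H](C(C)(C)O)CO2 | target

Total steps: 18. Longest linear sequence: 12 steps (1–5 then 12–18; the ring B line 7–11 then 12–18 is equally long).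

Steps most likely to fail, in route order

**Step 2.** The base may deprotonate C6 (next to only one ester) instead of C2. The crowded arylmagnesium may also add to an ester of a second molecule before DMF reaches it. The fallback replaces the two freely rotating ester directors by a ring-locked carbonyl that has only one ortho C–H.
- It starts from 1, which is saponified (LiOH) to 4-hydroxyisophthalic acid F1.
- The salicylic acid half of F1 is condensed with acetone (trifluoroacetic anhydride, trifluoroacetic acid) to 2,2-dimethyl-4-oxo-4H-1,3-benzodioxine-6-carboxylic acid F2, and MeI/K2CO3 gives its methyl ester F3.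
- Magnesiation of benzodioxin-4-ones next to the ring carbonyl is established chemistry. Here it should give the C5 arylmagnesium chloride F4, and DMF then gives the 5-formyl compound F5.
- The one-flask propynyl addition and iBu2AlH reduction of step 3, through the bromomagnesium alkoxide F6, also cleaves the acetonide and gives the phenol triol F7.
- Threefold silylation (TBSCl, imidazole) rejoins the route at 8.

**Step 12.** The aryl-stabilised, doubly ortho-flanked propargylic radical may be captured slowly by nickel, so that it dimerises or is reduced. The catalyst may also distinguish its two faces poorly. The fallback forms the same C1–aryl bond by conjugate addition and builds the alkyne afterwards, leaving C1 uncontrolled.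
- It starts from 4 and 21. Knoevenagel condensation of 4 with 3-methylisoxazol-5(4H)-one gives the arylidene isoxazolone F8.
- Aryllithium 21 is converted with MgBr2 into the arylmagnesium bromide F9, which adds 1,4 to F8 to give the diarylmethyl isoxazolone F10.
- Nitrosative fragmentation (NaNO2, FeSO4, aq AcOH) turns the heterocycle into the methyl alkyne of the diester F11. Any silyl group lost here is due for removal anyway.
- iBu2AlH gives the diol F12, and buffered Bu4NF gives 24 together with its (1R)-epimer F13.
- Because the dioxane centre is fixed, 24 and F13 are diastereomers. They are separated by chromatography, and the route resumes at 24.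

**Step 16.** Three processes could compete with the cascade:
- methyl may couple at the benzylic carbon before the alkyne inserts;
- the base may shift the propargylic C1–H towards an allene;
- slow methyl transfer may let the vinylpalladium be protonated.

The fallback separates ring closure from methyl delivery and brings in methyl as an electrophile. It starts from 27, where the same cyclic carbopalladation is ended by Miyaura-type borylation (B2pin2, KOAc, PdCl2(dppf), dioxane, 60 °C). Acetate is a much weaker base than phosphate, and this should give the (Z)-vinyl pinacol boronate F14. A separate Suzuki–Miyaura methylation of F14 with MeI (Pd2(dba)3, P(o-tolyl)3, K2CO3, DMF) rejoins the route at 29.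

Further compounds
F1 | step 2 | 4-hydroxyisophthalic acid | O=C(O)c1ccc(O)c(C(=O)O)c1
F2 | step 2 | 2,2-dimethyl-4-oxo-4H-1,3-benzodioxine-6-carboxylic acid | CC1(C)OC(=O)c2cc(C(=O)O)ccc2O1
F3 | step 2 | methyl 2,2-dimethyl-4-oxo-4H-1,3-benzodioxine-6-carboxylate | COC(=O)c1ccc2OC(C)(C)OC(=O)c2c1
F4 | step 2 | C5 arylmagnesium chloride of F3 | COC(=O)c1ccc2OC(C)(C)OC(=O)c2c1[Mg]Cl
F5 | step 2 | methyl 5-formyl-2,2-dimethyl-4-oxo-4H-1,3-benzodioxine-6-carboxylate | COC(=O)c1ccc2OC(C)(C)OC(=O)c2c1C=O
F6 | step 2 | bromomagnesium alkoxide from F5 and 5, racemic | CC#CC(O[Mg]Br)c1c(C(=O)OC)ccc2OC(C)(C)OC(=O)c12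
F7 | step 2 | racemic 1-[3-hydroxy-2,6-bis(hydroxymethyl)phenyl]but-2-yn-1-ol | CC#CC(O)c1c(CO)ccc(O)c1CO
F8 | step 12 | arylidene isoxazolone from 4 (alkene geometry immaterial) | COC(=O)c1ccc(O[Si](C)(C)C(C)(C)C)c(C(=O)OC)c1C=C1C(C)=NOC1=O
F9 | step 12 | arylmagnesium bromide from 21 | Cc1cc([Mg]Br)c2O[C@H](C(C)(C)O[Si](CC)(CC)CC)COc2c1
F10 | step 12 | diarylmethyl isoxazolone, both C1 epimers | COC(=O)c1ccc(O[Si](C)(C)C(C)(C)C)c(C(=O)OC)c1C(C1C(C)=NOC1=O)c1cc(C)cc2c1O[C@H](C(C)(C)O[Si](CC)(CC)CC)CO2
F11 | step 12 | diaryl propargylic diester, both C1 epimers | CC#CC(c1c(C(=O)OC)ccc(O[Si](C)(C)C(C)(C)C)c1C(=O)OC)c1cc(C)cc2c1O[C@H](C(C)(C)O[Si](CC)(CC)CC)CO2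
F12 | step 12 | diaryl propargylic diol, both C1 epimers | CC#CC(c1c(CO)ccc(O[Si](C)(C)C(C)(C)C)c1CO)c1cc(C)cc2c1O[C@H](C(C)(C)O[Si](CC)(CC)CC)CO2
F13 | step 12 | (1R)-epimer of tetraol 24 | CC#C[C@H](c1c(CO)ccc(O)c1CO)c1cc(C)cc2c1O[C@H](C(C)(C)O)CO2
F14 | step 16 | (Z)-vinyl pinacol boronate of the cyclised indane | C/C(B1OC(C)(C)C(C)(C)O1)=C1/Cc2ccc3OC(C)(C)OCc3c2[C@H]1c1cc(C)cc2c1O[C@H](C(C)(C)O)CO2
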